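The route rests on cutting the bond between the chain CH2 and the all-carbon quaternary stereocentre of the free-phenol half. This is the carbon that bears CH3, CH=CH2 and the E-styryl arm of the 4-hydroxyphenyl ring. The 3-methyl-3-vinyl unit is an SN2' retron: its vinyl group is the transposed C2=C3 alkene of a (2E,4E)-5-aryl-3-methylpenta-2,4-dienyl phosphate. A ligand-controlled copper-catalysed allylic alkylation with the primary Grignard reagent of the complete aryl tert-alkyl ether half forms the bond, sets the quaternary centre and releases the vinyl group in one operation. The Grignard precursor comes from commercial (S)-bakuchiol and an (S)-epoxide, which carries the carbinol centre.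

Key step: step 7

Assumption: (S)-(+)-bakuchiol is bought as the commercial single enantiomer, and the two chiral catalyst precursors (the L-fructose-derived Shi ketone and the leucinol-derived azolium salt) count as reagents of which either enantiomer can be had.

Step 1
Reactants: 1 5-bromo-2-methylpent-2-ene
Product: 2 (3S)-3-(2-bromoethyl)-2,2-dimethyloxirane
Conditions: L-fructose-derived Shi ketone (ent-Shi ketone, 30 mol %), KHSO5 (Oxone), K2CO3, Bu4NHSO4 (5 mol %), MeCN–CH2(OMe)2, aq. Na2B4O7/Na2(EDTA) buffer, pH 10.5, 0 °C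
Reagents that add atoms: potassium peroxymonosulfate KHSO5, [K+].[O-]S(=O)(=O)OO
Why: Shi asymmetric epoxidation, in which the chiral dioxirane formed from the L-fructose-derived ketone should transfer oxygen through the spiro transition state to the alkene face that gives the S epoxide (the D-fructose-derived ketone gives R on 2-methylalk-2-enes), while the primary bromide survives the cold pH 10.5 medium.

Step 2
Reactants: 2 (3S)-3-(2-bromoethyl)-2,2-dimethyloxirane; 3 (S)-(+)-bakuchiol, 4-[(1E,3S)-3-ethenyl-3,7-dimethylocta-1,6-dien-1-yl]phenol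
Product: 4 (3S)-1-bromo-4-{4-[(1E,3S)-3-ethenyl-3,7-dimethylocta-1,6-dien-1-yl]phenoxy}-4-methylpentan-3-ol
Conditions: 3 (1.5 equiv), BF3·OEt2 (10 mol %), CH2Cl2, −78 to −40 °C, 2 added slowly; Et3N quench
Reagents that add atoms: none
Why: Lewis acid-catalysed epoxide opening of borderline SN2 type, in which the phenol oxygen of 3 should attack the BF3-bound epoxide at the tertiary carbon that carries most of the positive charge, so that the aryl tert-alkyl ether forms while the C–O bond at the secondary carbon is not broken and its S configuration passes into the carbinol.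

Step 3
Reactants: 4 (3S)-1-bromo-4-{4-[(1E,3S)-3-ethenyl-3,7-dimethylocta-1,6-dien-1-yl]phenoxy}-4-methylpentan-3-ol
Product: 5 triethylsilyl ether of 4, {[(3S)-1-bromo-4-{4-[(1E,3S)-3-ethenyl-3,7-dimethylocta-1,6-dien-1-yl]phenoxy}-4-methylpentan-3-yl]oxy}triethylsilane
Conditions: Et3SiOTf, 2,6-lutidine, CH2Cl2, −78 to 0 °C
Reagents that add atoms: triethylsilyl trifluoromethanesulfonate, CC[Si](CC)(CC)OS(=O)(=O)C(F)(F)F
Why: Silyl ether formation with a silyl triflate and a hindered base masks the hindered secondary hydroxyl against the later organomagnesium stage without touching a stereocentre, the bromide or the alkenes.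

Step 4
Reactants: 6 4-[(tert-butyldimethylsilyl)oxy]benzaldehyde; 7 ethyl 4-(diethoxyphosphoryl)-3-methylbut-2-enoate (triethyl 3-methyl-4-phosphonocrotonate, commercial E/Z mixture)
Product: 9 ethyl (2E,4E)-5-{4-[(tert-butyldimethylsilyl)oxy]phenyl}-3-methylpenta-2,4-dienoate, via lithiated phosphonate 8 (not isolated)
Conditions: 7, LiN(SiMe3)2, THF–DMPU, −78 °C; then 6, −78 to 0 °C
Reagents that add atoms: none
Why: Vinylogous Horner–Wadsworth–Emmons olefination, in which the stabilised allylic phosphonate anion reacts at its phosphorus-bearing carbon with the non-enolisable aldehyde and loses phosphate to give the new 4E alkene, the 2E geometry being favoured by equilibration of the anion, and any 2Z isomer is to be removed by chromatography here or at 10.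

Step 5
Reactants: 9 ethyl (2E,4E)-5-{4-[(tert-butyldimethylsilyl)oxy]phenyl}-3-methylpenta-2,4-dienoate
Product: 10 (2E,4E)-5-{4-[(tert-butyldimethylsilyl)oxy]phenyl}-3-methylpenta-2,4-dien-1-ol
Conditions: i-Bu2AlH (2.5 equiv), CH2Cl2, −78 °C; aq. potassium sodium tartrate (KNaC4H4O6)
Reagents that add atoms: none
Why: 1,2-Reduction of the conjugated ester with an aluminium hydride gives the dienol without touching the diene geometry or the aryl silyl ether.

Step 6
Reactants: 10 (2E,4E)-5-{4-[(tert-butyldimethylsilyl)oxy]phenyl}-3-methylpenta-2,4-dien-1-ol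
Product: 11 (2E,4E)-5-{4-[(tert-butyldimethylsilyl)oxy]phenyl}-3-methylpenta-2,4-dien-1-yl diethyl phosphate
Conditions: ClP(O)(OEt)2, Et3N, DMAP (10 mol %), CH2Cl2, 0 °C; rapid filtration through Et3N-deactivated silica
Reagents that add atoms: diethyl chlorophosphate, CCOP(=O)(Cl)OCC
Why: O-Phosphorylation of the primary allylic alcohol under nucleophilic catalysis installs a leaving group that binds magnesium and favours SN2' attack, and the mildly basic medium avoids ionisation of the dienyl system.

Step 7
Reactants: 5 triethylsilyl ether bromide; 11 (2E,4E)-dienyl diethyl phosphate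
Product: 13 bis-silyl ether of (12'S)-bisbakuchiol C (secondary O-SiEt3 plus phenolic O-SiMe2t-Bu), via Grignard reagent 12 (not isolated)
Conditions: 5, Mg turnings (I2-activated), Et2O, 35 °C; solution of 12 added over 2 h to 11 (1.1 equiv), Cu(OTf)2 (3 mol %), chiral 1-mesityl-3-(1-hydroxy-4-methylpentan-2-yl)imidazolinium PF6 salt (4 mol %), Et2O–CH2Cl2, −30 °C
Reagents that add atoms: none
Why: The Grignard reagent 12 deprotonates the azolium salt, reduces Cu(OTf)2 to monovalent copper and transmetalates to an alkoxide-tethered NHC alkylcopper species, which binds the C2=C3 alkene of 11 anti to the magnesium-activated phosphate, adds oxidatively at C3 to a σ-allyl complex of trivalent copper and collapses by fast reductive elimination, so that the CH2–C3 bond forms while C1=C2 becomes the vinyl group. The closest known reaction type is the copper-catalysed enantioselective SN2' allylic alkylation of γ,γ-disubstituted allylic phosphates with primary alkyl Grignard reagents, which builds all-carbon quaternary centres, and 2,4-dienyl electrophiles are known to give skipped 1,4-dienes under such catalysis. No ring is closed. The one new stereocentre is controlled by the chiral carbene ligand, whose enantiomer is chosen so that the alkyl group reaches the Re face of C3 of the 2E alkene (S product), the flat E-styryl arm and the methyl group being told apart as aryl and methyl are in 3-arylbut-2-enyl phosphates, while the stereocentres of 12 are too remote to interfere. The step needs γ attack over α and ε attack, which the strongly donating carbene secures by speeding reductive elimination before the allylcopper can migrate, and ε attack is further disfavoured because it would break the conjugation of the C4=C5 bond with the silyloxyphenyl ring. It also needs geometrically pure 11, since the 2Z isomer would give the epimer, and chemoselectivity, which is given because the silyl ethers, the aryl tert-alkyl ether and the three alkenes of 12 are inert to organomagnesium and organocopper species at −30 °C.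

Step 8
Reactants: 13 bis-silyl ether of (12'S)-bisbakuchiol C
Product: 14 (12'S)-bisbakuchiol C
Conditions: Bu4NF (2.5 equiv), AcOH (2.5 equiv), THF, 0 °C to rt
Reagents that add atoms: none
Why: Fluoride-mediated desilylation cleaves the phenolic and the secondary silyl ether in one operation under buffered conditions that leave the aryl tert-alkyl ether, the alkenes and all three stereocentres untouched.

Compound list
1 | 5-bromo-2-methylpent-2-ene | CC(C)=CCCBr | starting material
2 | (3S)-3-(2-bromoethyl)-2,2-dimethyloxirane | CC1(C)O[C@H]1CCBr | intermediate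
3 | (S)-(+)-bakuchiol, 4-[(1E,3S)-3-ethenyl-3,7-dimethylocta-1,6-dien-1-yl]phenol | C=C[C@@](C)(/C=C/c1ccc(O)cc1)CCC=C(C)C | starting material
4 | (3S)-1-bromo-4-{4-[(1E,3S)-3-ethenyl-3,7-dimethylocta-1,6-dien-1-yl]phenoxy}-4-methylpentan-3-ol | C=C[C@@](C)(/C=C/c1ccc(OC(C)(C)[C@@H](O)CCBr)cc1)CCC=C(C)C | intermediate
5 | triethylsilyl ether of 4 | C=C[C@@](C)(/C=C/c1ccc(OC(C)(C)[C@@H](O[Si](CC)(CC)CC)CCBr)cc1)CCC=C(C)C | intermediate
6 | 4-[(tert-butyldimethylsilyl)oxy]benzaldehyde | O=Cc1ccc(O[Si](C)(C)C(C)(C)C)cc1 | starting material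
7 | ethyl 4-(diethoxyphosphoryl)-3-methylbut-2-enoate (commercial E/Z mixture) | CCOC(=O)C=C(C)CP(=O)(OCC)OCC | starting material
8 | lithiated phosphonate (lithium salt of the carbanion of 7) | [Li+].CCOC(=O)C=C(C)[CH-]P(=O)(OCC)OCC | intermediate
9 | ethyl (2E,4E)-5-{4-[(tert-butyldimethylsilyl)oxy]phenyl}-3-methylpenta-2,4-dienoate | CCOC(=O)/C=C(C)/C=C/c1ccc(O[Si](C)(C)C(C)(C)C)cc1 | intermediate
10 | (2E,4E)-5-{4-[(tert-butyldimethylsilyl)oxy]phenyl}-3-methylpenta-2,4-dien-1-ol | OC/C=C(C)/C=C/c1ccc(O[Si](C)(C)C(C)(C)C)cc1 | intermediate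
11 | (2E,4E)-5-{4-[(tert-butyldimethylsilyl)oxy]phenyl}-3-methylpenta-2,4-dien-1-yl diethyl phosphate | CCOP(=O)(OCC)OC/C=C(C)/C=C/c1ccc(O[Si](C)(C)C(C)(C)C)cc1 | intermediate
12 | Grignard reagent of 5 (C–Br replaced by C–MgBr) | C=C[C@@](C)(/C=C/c1ccc(OC(C)(C)[C@@H](O[Si](CC)(CC)CC)CC[Mg]Br)cc1)CCC=C(C)C | intermediate
13 | bis-silyl ether of (12'S)-bisbakuchiol C (secondary O-SiEt3, phenolic O-SiMe2t-Bu; both quaternary centres S, carbinol S) | C=C[C@@](C)(/C=C/c1ccc(OC(C)(C)[C@@H](O[Si](CC)(CC)CC)CC[C@@](C)(C=C)/C=C/c2ccc(O[Si](C)(C)C(C)(C)C)cc2)cc1)CCC=C(C)C | intermediate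
14 | (12'S)-bisbakuchiol C | C=C[C@@](C)(/C=C/c1ccc(OC(C)(C)[C@@H](O)CC[C@@](C)(C=C)/C=C/c2ccc(O)cc2)cc1)CCC=C(C)C | target

Total step count: 8.
Longest linear sequence: 5 steps (1, 2, 3, 7, 8; the branch 4, 5, 6, 7, 8 is equally long).

Steps most likely to fail

**Step 7.**
- **Risk:** competing attack at the α or ε terminus of the dienyl system, poor facial selectivity at C3, ionisation of the phosphate before coupling, and Wurtz coupling during magnesium insertion.
- **Fallback:** lithiation–borylation followed by Zweifel olefination. It sets out from 5 (and from 6 for the partner) and comes back at 13.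
- Bromide 5 is borylated (B2pin2, CuI, PPh3, LiOMe, DMF, rt) to the primary pinacol boronic ester F1.
- Aldehyde 6 is taken by Wittig olefination with Ph3P=CHC(O)CH3 to the E-enone F2.
- Corey–Bakshi–Shibata reduction ((R)-Me-CBS, catecholborane, toluene, −78 °C, alkenyl as the large group) then gives the (S)-allylic alcohol F3, and i-Pr2NC(O)Cl/Et3N gives the (S)-N,N-diisopropylcarbamate F4.
- F4 is deprotonated with retention (s-BuLi, TMEDA, Et2O, −78 °C) and captured by F1 with retention.
- An invertive 1,2-migration of the CH2 group from boron to carbon then forms the same CH2–C bond stereospecifically and gives the tertiary allylic boronic ester F5.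
- Zweifel olefination (CH2=CHMgBr, then I2, then NaOMe/MeOH, −78 °C to rt) replaces boron by vinyl with retention and gives 13.

**Step 2.**
- **Risk:** hydride shift of the activated epoxide to a ketone (Meinwald rearrangement), attack through the ortho carbon instead of the oxygen of the phenol, and acid-induced cyclisation or oligomerisation of the bakuchiol side chain.
- **Fallback:** base-mediated ether formation next to a carbonyl group, with the carbinol centre set afterwards by reduction. It sets out from 3 and comes back at 4.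
- Phenol 3 is alkylated with the known reagent 2-bromo-N-methoxy-N,2-dimethylpropanamide (Cs2CO3, DMF, 50 °C) to the Weinreb amide F6.
- MeMgBr (THF, 0 °C) gives the methyl ketone F7.
- Its only possible enolate (LiN(i-Pr)2, THF, −78 °C) is hydroxymethylated with gaseous formaldehyde to the β-hydroxy ketone F8.
- Corey–Bakshi–Shibata reduction ((R)-Me-CBS, excess catecholborane, toluene, −78 °C, the C(CH3)2OAr group as the large substituent) should give the (S)-1,3-diol F9.
- Appel bromination of the primary hydroxyl (CBr4, PPh3, CH2Cl2, 0 °C) gives 4.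

**Step 1.**
- **Risk:** incomplete facial selectivity of oxygen transfer to a small alkene whose faces differ little. This would surface later as a carbinol epimer that is hard to separate. Evaporative loss of the low-boiling product is a second concern.
- **Fallback:** the carbinol configuration is corrected after ether formation by an oxidation–reduction pair. It sets out from 4 and comes back at 4.
- Dess–Martin oxidation (CH2Cl2, NaHCO3, 0 °C) gives the β-bromo ketone F10.
- Corey–Bakshi–Shibata reduction ((R)-Me-CBS, catecholborane, toluene, −78 °C) should return 4 with the S carbinol now set by the catalyst, whatever the purity of the epoxide was.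

Further compounds
F1 | step 7 | primary pinacol boronic ester derived from 5 | C=C[C@@](C)(/C=C/c1ccc(OC(C)(C)[C@@H](O[Si](CC)(CC)CC)CCB2OC(C)(C)C(C)(C)O2)cc1)CCC=C(C)C
F2 | step 7 | (E)-4-{4-[(tert-butyldimethylsilyl)oxy]phenyl}but-3-en-2-one | CC(=O)/C=C/c1ccc(O[Si](C)(C)C(C)(C)C)cc1
F3 | step 7 | (2S,3E)-4-{4-[(tert-butyldimethylsilyl)oxy]phenyl}but-3-en-2-ol | C[C@H](O)/C=C/c1ccc(O[Si](C)(C)C(C)(C)C)cc1
F4 | step 7 | (2S,3E)-4-{4-[(tert-butyldimethylsilyl)oxy]phenyl}but-3-en-2-yl N,N-diisopropylcarbamate | C[C@H](OC(=O)N(C(C)C)C(C)C)/C=C/c1ccc(O[Si](C)(C)C(C)(C)C)cc1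
F5 | step 7 | tertiary allylic pinacol boronic ester (boron in place of the vinyl group of 13) | C=C[C@@](C)(/C=C/c1ccc(OC(C)(C)[C@@H](O[Si](CC)(CC)CC)CC[C@@](C)(B2OC(C)(C)C(C)(C)O2)/C=C/c3ccc(O[Si](C)(C)C(C)(C)C)cc3)cc1)CCC=C(C)C
F6 | step 2 | 2-{4-[(1E,3S)-3-ethenyl-3,7-dimethylocta-1,6-dien-1-yl]phenoxy}-N-methoxy-N,2-dimethylpropanamide | C=C[C@@](C)(/C=C/c1ccc(OC(C)(C)C(=O)N(C)OC)cc1)CCC=C(C)C
F7 | step 2 | 3-{4-[(1E,3S)-3-ethenyl-3,7-dimethylocta-1,6-dien-1-yl]phenoxy}-3-methylbutan-2-one | C=C[C@@](C)(/C=C/c1ccc(OC(C)(C)C(C)=O)cc1)CCC=C(C)C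
F8 | step 2 | 4-{4-[(1E,3S)-3-ethenyl-3,7-dimethylocta-1,6-dien-1-yl]phenoxy}-1-hydroxy-4-methylpentan-3-one | C=C[C@@](C)(/C=C/c1ccc(OC(C)(C)C(=O)CCO)cc1)CCC=C(C)C
F9 | step 2 | (3S)-4-{4-[(1E,3S)-3-ethenyl-3,7-dimethylocta-1,6-dien-1-yl]phenoxy}-4-methylpentane-1,3-diol | C=C[C@@](C)(/C=C/c1ccc(OC(C)(C)[C@@H](O)CCO)cc1)CCC=C(C)C
F10 | step 1 | 1-bromo-4-{4-[(1E,3S)-3-ethenyl-3,7-dimethylocta-1,6-dien-1-yl]phenoxy}-4-methylpentan-3-one | C=C[C@@](C)(/C=C/c1ccc(OC(C)(C)C(=O)CCBr)cc1)CCC=C(C)C
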